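**Retrosynthetic overview**
1. Feature: in ring D the hydroxyl carbon C4 has the ring C ether carbon C1 para to it and the ring E ether carbon C5 and the hydroxyl carbon C3 ortho to it. A formyl group on C4 therefore activates three C–F bonds for SNAr and is afterwards converted into the C4 hydroxyl by Baeyer–Villiger/Dakin oxidation.
2. Target 45 ⇐ hydrogenolysis of 17 benzyl ethers ⇐ Dakin oxidation ⇐ benzyloxide for the last fluoride ⇐ union of phenol 21 (rings A–C, para fluoride) and phenol 39 (rings E–G, ortho fluoride) on 2,4,6-trifluorobenzaldehyde 6.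
3. Phenol 21: rings B and C are grown in turn on a hindered phenol by the same three operations (para SNAr on a trifluorobenzaldehyde, exchange of both ortho fluorides for benzyloxy, Baeyer–Villiger to the next phenol). Ring C uses the 3-OMOM hub 15, so its C2 oxygen is freed last.
4. Phenol 39: ring E block 29 (from 3,4,5-trihydroxybenzaldehyde, its C1 oxygen masked as a MOM ether) is extended in the same way through ring F to ring G, then the MOM group is removed.
5. No ring is formed: all seven benzene rings are bought. Ether bonds are made in the order A–B, B–C and E–F, F–G, then C–D and D–E together.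

Key step: step 26

Remark: the target has no stereocentre. Compounds 1, 6, 11 and 22 are taken as purchased. Rings are lettered A to G from the 2,4,6-trihydroxyphenoxy end, with these locants: ring B C1 (O to A), C4 (O to C); ring C C1 (O to B), C2 (O to D); ring D C1 (O to C), C5 (O to E), hydroxyls at C3 and C4; ring E C1 (O to D), C6 (O to F); ring F C1 (O to E), C4 (O to G); ring G C1 (O to F).

**Rings A to C (phenol 21)**

Step 1
Reactants: 1 1,3,5-tris(benzyloxy)benzene
Product: 3 2,4,6-tris(benzyloxy)benzaldehyde, via iminium chloride 2 (not isolated)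
Conditions: POCl3, DMF, 0 to 50 °C; then ice water
Reagents that add atoms: N,N-dimethylformamide CN(C)C=O; water O
Why: Vilsmeier–Haack formylation, in which the three free positions of 1 are equivalent and strongly activated and the formylated product is too deactivated to react again.

Step 2
Reactants: 3 2,4,6-tris(benzyloxy)benzaldehyde
Product: 5 2,4,6-tris(benzyloxy)phenol, via aryl formate 4 (not isolated)
Conditions: mCPBA, CH2Cl2, 0 °C to rt; then K2CO3, MeOH, rt
Reagents that add atoms: 3-chloroperoxybenzoic acid OOC(=O)c1cccc(Cl)c1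
Why: Baeyer–Villiger (Dakin-type) oxidation, in which the aryl group carrying two ortho and one para alkoxy substituents migrates and the formate is then methanolysed.

Step 3
Reactants: 5 2,4,6-tris(benzyloxy)phenol, 6 2,4,6-trifluorobenzaldehyde
Product: 7 2,6-difluoro-4-[2,4,6-tris(benzyloxy)phenoxy]benzaldehyde
Conditions: Cs2CO3, DMF, 0 °C to rt (6 in slight excess)
Reagents that add atoms: none
Why: SNAr through a formyl-stabilised Meisenheimer anion, in which the phenoxide flanked by two benzyloxy groups should take the open para fluoride and the new aryloxy donor slows a second substitution.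

Step 4
Reactants: 7 2,6-difluoro-4-[2,4,6-tris(benzyloxy)phenoxy]benzaldehyde
Product: 8 2,6-bis(benzyloxy)-4-[2,4,6-tris(benzyloxy)phenoxy]benzaldehyde
Conditions: BnOH, NaH, DMF, 0 to 40 °C
Reagents that add atoms: benzyl alcohol OCc1ccccc1
Why: twofold SNAr of the two formyl-activated ortho fluorides by sodium benzyloxide, with fluoride a far better leaving group than the para aryloxide so that the diaryl ether should stay intact.

Step 5
Reactants: 8 2,6-bis(benzyloxy)-4-[2,4,6-tris(benzyloxy)phenoxy]benzaldehyde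
Product: 10 2,6-bis(benzyloxy)-4-[2,4,6-tris(benzyloxy)phenoxy]phenol (rings A–B phenol), via aryl formate 9 (not isolated)
Conditions: mCPBA, CH2Cl2, 0 °C to rt; then K2CO3, MeOH, rt
Reagents that add atoms: 3-chloroperoxybenzoic acid OOC(=O)c1cccc(Cl)c1
Why: Baeyer–Villiger (Dakin-type) oxidation of an aldehyde with two ortho alkoxy groups and a para aryloxy group, which turns the formyl carbon into the ring B C4 hydroxyl.

Step 6
Reactants: 11 2,4,6-trifluorophenol
Product: 12 1,3,5-trifluoro-2-(methoxymethoxy)benzene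
Conditions: MOMCl, K2CO3, DMF, 0 °C to rt
Reagents that add atoms: chloromethyl methyl ether COCCl
Why: Williamson-type O-alkylation of an acidic phenol, giving an acetal that withstands the bases and the peracid used later and can be removed beside benzyl ethers.

Step 7
Reactants: 12 1,3,5-trifluoro-2-(methoxymethoxy)benzene
Product: 15 2,4,6-trifluoro-3-(methoxymethoxy)benzaldehyde, via aryllithium 13 (not isolated), via lithium aminoalkoxide 14 (not isolated)
Conditions: LiN(i-Pr)2 (LDA), THF, −78 °C; then DMF, −78 °C; then AcOH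
Reagents that add atoms: N,N-dimethylformamide CN(C)C=O
Why: directed ortho-lithiation and formylation, in which the two ring hydrogens of 12 are equivalent, each lies between two fluorines, and the aryllithium is stable to fluoride loss at −78 °C.

Step 8
Reactants: 10 rings A–B phenol, 15 2,4,6-trifluoro-3-(methoxymethoxy)benzaldehyde
Product: 16 4-{2,6-bis(benzyloxy)-4-[2,4,6-tris(benzyloxy)phenoxy]phenoxy}-2,6-difluoro-3-(methoxymethoxy)benzaldehyde
Conditions: Cs2CO3, DMF, 0 °C to rt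
Reagents that add atoms: none
Why: SNAr in which the three fluorides are mutually meta, so the OMOM carbon bears the same share of Meisenheimer charge for each site and sterics should send the doubly ortho-substituted phenoxide to the para carbon, away from the formyl group that shields both ortho fluorides.

Step 9
Reactants: 16 the para-aryloxy difluoro aldehyde
Product: 17 2,6-bis(benzyloxy)-4-{2,6-bis(benzyloxy)-4-[2,4,6-tris(benzyloxy)phenoxy]phenoxy}-3-(methoxymethoxy)benzaldehyde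
Conditions: BnOH, NaH, DMF, 0 to 50 °C
Reagents that add atoms: benzyl alcohol OCc1ccccc1
Why: twofold SNAr of the remaining fluorides, both ortho to the formyl group, by sodium benzyloxide, with the MOM acetal inert to alkoxide.

Step 10
Reactants: 17 the ring C aldehyde
Product: 19 2,6-bis(benzyloxy)-4-{2,6-bis(benzyloxy)-4-[2,4,6-tris(benzyloxy)phenoxy]phenoxy}-3-(methoxymethoxy)phenol, via aryl formate 18 (not isolated)
Conditions: mCPBA, CH2Cl2, 0 °C to rt; then K2CO3, MeOH, rt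
Reagents that add atoms: 3-chloroperoxybenzoic acid OOC(=O)c1cccc(Cl)c1
Why: Baeyer–Villiger (Dakin-type) oxidation of the electron-rich aldehyde, which places a hydroxyl on C4 of ring C.

Step 11
Reactants: 19 the ring C C4 phenol
Product: 20 1,2,3-tris(benzyloxy)-5-{2,6-bis(benzyloxy)-4-[2,4,6-tris(benzyloxy)phenoxy]phenoxy}-4-(methoxymethoxy)benzene
Conditions: BnBr, K2CO3, DMF, 60 °C
Reagents that add atoms: benzyl bromide BrCc1ccccc1
Why: Williamson etherification of the only free phenol, which in DMF proceeds even between two ortho benzyloxy groups.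

Step 12
Reactants: 20 the rings A–C MOM ether
Product: 21 2,3,4-tris(benzyloxy)-6-{2,6-bis(benzyloxy)-4-[2,4,6-tris(benzyloxy)phenoxy]phenoxy}phenol (rings A–C phenol, free OH at C2 of ring C)
Conditions: HCl (cat.), MeOH–THF, 45 °C
Reagents that add atoms: none
Why: acid-catalysed transacetalisation cleaves the MOM ether, while benzyl aryl ethers and diaryl ethers are inert to dilute acid.

**Rings E to G (phenol 39)**

Step 13
Reactants: 22 3,4,5-trihydroxybenzaldehyde
Product: 23 3,4,5-tris(benzyloxy)benzaldehyde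
Conditions: BnBr, K2CO3, DMF, 60 °C
Reagents that add atoms: benzyl bromide BrCc1ccccc1
Why: threefold Williamson etherification, with the formyl group keeping the phenoxides from C-alkylation.

Step 14
Reactants: 23 3,4,5-tris(benzyloxy)benzaldehyde
Product: 25 3,4,5-tris(benzyloxy)phenol, via aryl formate 24 (not isolated)
Conditions: mCPBA, CH2Cl2, 0 °C to rt; then K2CO3, MeOH, rt
Reagents that add atoms: 3-chloroperoxybenzoic acid OOC(=O)c1cccc(Cl)c1
Why: Baeyer–Villiger (Dakin-type) oxidation, in which the para benzyloxy group makes the aryl group the migrating one.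

Step 15
Reactants: 25 3,4,5-tris(benzyloxy)phenol
Product: 26 2,3,4-tris(benzyloxy)-6-hydroxybenzaldehyde
Conditions: MgCl2, Et3N, (CH2O)n, MeCN, reflux; then aq HCl
Reagents that add atoms: formaldehyde (from paraformaldehyde) C=O
Why: magnesium-mediated ortho-formylation of a phenol (Casnati–Skattebøl), in which the magnesium phenoxide delivers formaldehyde only ortho to oxygen, the two ortho positions are equivalent, and the salicylaldehyde chelate resists a second formylation.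

Step 16
Reactants: 26 2,3,4-tris(benzyloxy)-6-hydroxybenzaldehyde
Product: 27 2,3,4-tris(benzyloxy)-6-(methoxymethoxy)benzaldehyde
Conditions: MOMCl, K2CO3, DMF, 0 °C to rt
Reagents that add atoms: chloromethyl methyl ether COCCl
Why: Williamson-type O-alkylation, masking the future ring E C1 hydroxyl with a group orthogonal to benzyl.

Step 17
Reactants: 27 2,3,4-tris(benzyloxy)-6-(methoxymethoxy)benzaldehyde
Product: 29 2,3,4-tris(benzyloxy)-6-(methoxymethoxy)phenol (ring E block), via aryl formate 28 (not isolated)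
Conditions: mCPBA, CH2Cl2, 0 °C to rt; then K2CO3, MeOH, rt
Reagents that add atoms: 3-chloroperoxybenzoic acid OOC(=O)c1cccc(Cl)c1
Why: Baeyer–Villiger (Dakin-type) oxidation of a 2,4,6-trioxygenated benzaldehyde, which sets the ring E C6 hydroxyl next to the masked C1 oxygen.

Step 18
Reactants: 29 ring E block, 6 2,4,6-trifluorobenzaldehyde
Product: 30 2,6-difluoro-4-[2,3,4-tris(benzyloxy)-6-(methoxymethoxy)phenoxy]benzaldehyde
Conditions: Cs2CO3, DMF, 0 °C to rt (6 in slight excess)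
Reagents that add atoms: none
Why: SNAr of the para fluoride by a doubly ortho-substituted phenoxide, for the same steric reason as in step 3.

Step 19
Reactants: 30 the ring F difluoro aldehyde
Product: 31 2,6-bis(benzyloxy)-4-[2,3,4-tris(benzyloxy)-6-(methoxymethoxy)phenoxy]benzaldehyde
Conditions: BnOH, NaH, DMF, 0 to 40 °C
Reagents that add atoms: benzyl alcohol OCc1ccccc1
Why: twofold SNAr of the formyl-activated ortho fluorides by sodium benzyloxide.

Step 20
Reactants: 31 the ring F aldehyde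
Product: 33 2,6-bis(benzyloxy)-4-[2,3,4-tris(benzyloxy)-6-(methoxymethoxy)phenoxy]phenol (rings E–F phenol), via aryl formate 32 (not isolated)
Conditions: mCPBA, CH2Cl2, 0 °C to rt; then K2CO3, MeOH, rt
Reagents that add atoms: 3-chloroperoxybenzoic acid OOC(=O)c1cccc(Cl)c1
Why: Baeyer–Villiger (Dakin-type) oxidation, which turns the formyl carbon into the ring F C4 hydroxyl.

Step 21
Reactants: 33 rings E–F phenol, 6 2,4,6-trifluorobenzaldehyde
Product: 34 4-{2,6-bis(benzyloxy)-4-[2,3,4-tris(benzyloxy)-6-(methoxymethoxy)phenoxy]phenoxy}-2,6-difluorobenzaldehyde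
Conditions: Cs2CO3, DMF, 0 °C to rt (6 in slight excess)
Reagents that add atoms: none
Why: SNAr of the para fluoride by the phenoxide flanked by two benzyloxy groups, as in step 3.

Step 22
Reactants: 34 the ring G difluoro aldehyde
Product: 35 2,6-bis(benzyloxy)-4-{2,6-bis(benzyloxy)-4-[2,3,4-tris(benzyloxy)-6-(methoxymethoxy)phenoxy]phenoxy}benzaldehyde
Conditions: BnOH, NaH, DMF, 0 to 40 °C
Reagents that add atoms: benzyl alcohol OCc1ccccc1
Why: twofold SNAr of the formyl-activated ortho fluorides by sodium benzyloxide.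

Step 23
Reactants: 35 the ring G aldehyde
Product: 37 2,6-bis(benzyloxy)-4-{2,6-bis(benzyloxy)-4-[2,3,4-tris(benzyloxy)-6-(methoxymethoxy)phenoxy]phenoxy}phenol, via aryl formate 36 (not isolated)
Conditions: mCPBA, CH2Cl2, 0 °C to rt; then K2CO3, MeOH, rt
Reagents that add atoms: 3-chloroperoxybenzoic acid OOC(=O)c1cccc(Cl)c1
Why: Baeyer–Villiger (Dakin-type) oxidation, which gives the ring G C4 hydroxyl.

Step 24
Reactants: 37 the ring G C4 phenol
Product: 38 1,2,3-tris(benzyloxy)-5-{2,6-bis(benzyloxy)-4-[2,3,4-tris(benzyloxy)-6-(methoxymethoxy)phenoxy]phenoxy}benzene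
Conditions: BnBr, K2CO3, DMF, 60 °C
Reagents that add atoms: benzyl bromide BrCc1ccccc1
Why: Williamson etherification of the only free phenol, completing the 3,4,5-tris(benzyloxy)phenyl ring G.

Step 25
Reactants: 38 the rings E–G MOM ether
Product: 39 3,4,5-tris(benzyloxy)-2-{3,5-bis(benzyloxy)-4-[3,4,5-tris(benzyloxy)phenoxy]phenoxy}phenol (rings E–G phenol, free OH at C1 of ring E)
Conditions: HCl (cat.), MeOH–THF, 45 °C
Reagents that add atoms: none
Why: acid-catalysed transacetalisation removes the MOM group and leaves the eight benzyl ethers untouched.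

**Union at ring D and end game**

Step 26
Reactants: 21 rings A–C phenol, 6 2,4,6-trifluorobenzaldehyde, 39 rings E–G phenol
Product: 41 2-fluoro-4-(aryloxy of 21)-6-(aryloxy of 39)benzaldehyde (hexadecabenzyl ether), via para-aryloxy difluorobenzaldehyde 40 (not isolated)
Conditions: 21, 6 (1.0 equiv), Cs2CO3, DMF, 0 °C to rt; then 39 (1.05 equiv), Cs2CO3, 50 °C
Reagents that add atoms: none
Why: Both C–O bonds arise by addition–elimination, each cesium phenoxide adding to a C–F carbon of 6 to give a Meisenheimer anion delocalised onto the formyl oxygen before fluoride leaves; the closest known reaction type is the SNAr of ortho- and para-fluorobenzaldehydes with phenoxides. No ring is closed and no stereocentre is created. The step needs site selectivity in the first substitution: the phenoxide of 21 is flanked by the ring B aryloxy group and a benzyloxy group, and with the non-chelating cesium counter-ion in DMF it should add at the open para carbon, away from the formyl group, to give 40. In 40 the two ortho fluorides are equivalent, so the less hindered phenoxide of 39 can give only one product, which forms the C1–O and C5–O bonds of ring D. A third substitution is held back because the ring of 41 carries two aryloxy donors and no excess phenoxide is present, and using exactly one equivalent of 6 keeps 39 from meeting unreacted hub.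

Step 27
Reactants: 41 the fluoro aldehyde
Product: 42 2-(benzyloxy)-4-(aryloxy of 21)-6-(aryloxy of 39)benzaldehyde (heptadecabenzyl ether)
Conditions: BnOH, NaH, DMF, 0 to 50 °C
Reagents that add atoms: benzyl alcohol OCc1ccccc1
Why: SNAr of the last fluoride, still ortho to the formyl group and on a carbon that bears no donor at its ortho or para positions, by sodium benzyloxide.

Step 28
Reactants: 42 the ring D aldehyde
Product: 44 2-(benzyloxy)-4-(aryloxy of 21)-6-(aryloxy of 39)phenol (heptadecabenzyl ether of the target, free OH at C4 of ring D), via aryl formate 43 (not isolated)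
Conditions: mCPBA, CH2Cl2, 0 °C to rt; then K2CO3, MeOH, rt
Reagents that add atoms: 3-chloroperoxybenzoic acid OOC(=O)c1cccc(Cl)c1
Why: Baeyer–Villiger (Dakin-type) oxidation, in which the tri-oxygenated ring D migrates and the formyl carbon becomes the C4 hydroxyl.

Step 29
Reactants: 44 the heptadecabenzyl ether
Product: 45 CNP0130704.0 (target)
Conditions: H2 (1 atm), Pd/C, THF–MeOH, rt, degassed solvents
Reagents that add atoms: none
Why: catalytic hydrogenolysis cleaves all 17 benzyl aryl ethers and leaves the six diaryl ether bonds intact.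

**Compound list**
1 | 1,3,5-tris(benzyloxy)benzene | c1(OCc9ccccc9)cc(OCc9ccccc9)cc(OCc9ccccc9)c1 | starting material
2 | [2,4,6-tris(benzyloxy)benzylidene]dimethyliminium chloride | C[N+](C)=Cc1c(OCc9ccccc9)cc(OCc9ccccc9)cc1OCc9ccccc9.[Cl-] | intermediate (not isolated)
3 | 2,4,6-tris(benzyloxy)benzaldehyde | O=Cc1c(OCc9ccccc9)cc(OCc9ccccc9)cc1OCc9ccccc9 | intermediate
4 | 2,4,6-tris(benzyloxy)phenyl formate | O=COc1c(OCc9ccccc9)cc(OCc9ccccc9)cc1OCc9ccccc9 | intermediate (not isolated)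
5 | 2,4,6-tris(benzyloxy)phenol | Oc1c(OCc9ccccc9)cc(OCc9ccccc9)cc1OCc9ccccc9 | intermediate
6 | 2,4,6-trifluorobenzaldehyde | O=Cc1c(F)cc(F)cc1F | starting material
7 | 2,6-difluoro-4-[2,4,6-tris(benzyloxy)phenoxy]benzaldehyde | O=Cc1c(F)cc(Oc2c(OCc9ccccc9)cc(OCc9ccccc9)cc2OCc9ccccc9)cc1F | intermediate
8 | 2,6-bis(benzyloxy)-4-[2,4,6-tris(benzyloxy)phenoxy]benzaldehyde | O=Cc1c(OCc9ccccc9)cc(Oc2c(OCc9ccccc9)cc(OCc9ccccc9)cc2OCc9ccccc9)cc1OCc9ccccc9 | intermediate
9 | 2,6-bis(benzyloxy)-4-[2,4,6-tris(benzyloxy)phenoxy]phenyl formate | O=COc1c(OCc9ccccc9)cc(Oc2c(OCc9ccccc9)cc(OCc9ccccc9)cc2OCc9ccccc9)cc1OCc9ccccc9 | intermediate (not isolated)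
10 | 2,6-bis(benzyloxy)-4-[2,4,6-tris(benzyloxy)phenoxy]phenol (rings A–B phenol) | Oc1c(OCc9ccccc9)cc(Oc2c(OCc9ccccc9)cc(OCc9ccccc9)cc2OCc9ccccc9)cc1OCc9ccccc9 | intermediate
11 | 2,4,6-trifluorophenol | Oc1c(F)cc(F)cc1F | starting material
12 | 1,3,5-trifluoro-2-(methoxymethoxy)benzene | COCOc1c(F)cc(F)cc1F | intermediate
13 | [2,4,6-trifluoro-3-(methoxymethoxy)phenyl]lithium | [Li]c1c(F)c(OCOC)c(F)cc1F | intermediate (not isolated)
14 | lithium (dimethylamino)[2,4,6-trifluoro-3-(methoxymethoxy)phenyl]methanolate (racemic) | [Li+].[O-]C(N(C)C)c1c(F)c(OCOC)c(F)cc1F | intermediate (not isolated)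
15 | 2,4,6-trifluoro-3-(methoxymethoxy)benzaldehyde | O=Cc1c(F)c(OCOC)c(F)cc1F | intermediate
16 | 4-{2,6-bis(benzyloxy)-4-[2,4,6-tris(benzyloxy)phenoxy]phenoxy}-2,6-difluoro-3-(methoxymethoxy)benzaldehyde | O=Cc1c(F)c(OCOC)c(Oc2c(OCc9ccccc9)cc(Oc3c(OCc9ccccc9)cc(OCc9ccccc9)cc3OCc9ccccc9)cc2OCc9ccccc9)cc1F | intermediate
17 | 2,6-bis(benzyloxy)-4-{2,6-bis(benzyloxy)-4-[2,4,6-tris(benzyloxy)phenoxy]phenoxy}-3-(methoxymethoxy)benzaldehyde | O=Cc1c(OCc9ccccc9)c(OCOC)c(Oc2c(OCc9ccccc9)cc(Oc3c(OCc9ccccc9)cc(OCc9ccccc9)cc3OCc9ccccc9)cc2OCc9ccccc9)cc1OCc9ccccc9 | intermediate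
18 | 2,6-bis(benzyloxy)-4-{2,6-bis(benzyloxy)-4-[2,4,6-tris(benzyloxy)phenoxy]phenoxy}-3-(methoxymethoxy)phenyl formate | O=COc1c(OCc9ccccc9)c(OCOC)c(Oc2c(OCc9ccccc9)cc(Oc3c(OCc9ccccc9)cc(OCc9ccccc9)cc3OCc9ccccc9)cc2OCc9ccccc9)cc1OCc9ccccc9 | intermediate (not isolated)
19 | 2,6-bis(benzyloxy)-4-{2,6-bis(benzyloxy)-4-[2,4,6-tris(benzyloxy)phenoxy]phenoxy}-3-(methoxymethoxy)phenol | Oc1c(OCc9ccccc9)c(OCOC)c(Oc2c(OCc9ccccc9)cc(Oc3c(OCc9ccccc9)cc(OCc9ccccc9)cc3OCc9ccccc9)cc2OCc9ccccc9)cc1OCc9ccccc9 | intermediate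
20 | 1,2,3-tris(benzyloxy)-5-{2,6-bis(benzyloxy)-4-[2,4,6-tris(benzyloxy)phenoxy]phenoxy}-4-(methoxymethoxy)benzene | COCOc1c(OCc9ccccc9)c(OCc9ccccc9)c(OCc9ccccc9)cc1Oc2c(OCc9ccccc9)cc(Oc3c(OCc9ccccc9)cc(OCc9ccccc9)cc3OCc9ccccc9)cc2OCc9ccccc9 | intermediate
21 | 2,3,4-tris(benzyloxy)-6-{2,6-bis(benzyloxy)-4-[2,4,6-tris(benzyloxy)phenoxy]phenoxy}phenol (rings A–C phenol) | Oc1c(OCc9ccccc9)c(OCc9ccccc9)c(OCc9ccccc9)cc1Oc2c(OCc9ccccc9)cc(Oc3c(OCc9ccccc9)cc(OCc9ccccc9)cc3OCc9ccccc9)cc2OCc9ccccc9 | intermediate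
22 | 3,4,5-trihydroxybenzaldehyde | O=Cc1cc(O)c(O)c(O)c1 | starting material
23 | 3,4,5-tris(benzyloxy)benzaldehyde | O=Cc1cc(OCc9ccccc9)c(OCc9ccccc9)c(OCc9ccccc9)c1 | intermediate
24 | 3,4,5-tris(benzyloxy)phenyl formate | O=COc1cc(OCc9ccccc9)c(OCc9ccccc9)c(OCc9ccccc9)c1 | intermediate (not isolated)
25 | 3,4,5-tris(benzyloxy)phenol | Oc1cc(OCc9ccccc9)c(OCc9ccccc9)c(OCc9ccccc9)c1 | intermediate
26 | 2,3,4-tris(benzyloxy)-6-hydroxybenzaldehyde | O=Cc1c(O)cc(OCc9ccccc9)c(OCc9ccccc9)c1OCc9ccccc9 | intermediate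
27 | 2,3,4-tris(benzyloxy)-6-(methoxymethoxy)benzaldehyde | O=Cc1c(OCOC)cc(OCc9ccccc9)c(OCc9ccccc9)c1OCc9ccccc9 | intermediate
28 | 2,3,4-tris(benzyloxy)-6-(methoxymethoxy)phenyl formate | O=COc1c(OCOC)cc(OCc9ccccc9)c(OCc9ccccc9)c1OCc9ccccc9 | intermediate (not isolated)
29 | 2,3,4-tris(benzyloxy)-6-(methoxymethoxy)phenol (ring E block) | Oc1c(OCOC)cc(OCc9ccccc9)c(OCc9ccccc9)c1OCc9ccccc9 | intermediate
30 | 2,6-difluoro-4-[2,3,4-tris(benzyloxy)-6-(methoxymethoxy)phenoxy]benzaldehyde | O=Cc1c(F)cc(Oc2c(OCOC)cc(OCc9ccccc9)c(OCc9ccccc9)c2OCc9ccccc9)cc1F | intermediate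
31 | 2,6-bis(benzyloxy)-4-[2,3,4-tris(benzyloxy)-6-(methoxymethoxy)phenoxy]benzaldehyde | O=Cc1c(OCc9ccccc9)cc(Oc2c(OCOC)cc(OCc9ccccc9)c(OCc9ccccc9)c2OCc9ccccc9)cc1OCc9ccccc9 | intermediate
32 | 2,6-bis(benzyloxy)-4-[2,3,4-tris(benzyloxy)-6-(methoxymethoxy)phenoxy]phenyl formate | O=COc1c(OCc9ccccc9)cc(Oc2c(OCOC)cc(OCc9ccccc9)c(OCc9ccccc9)c2OCc9ccccc9)cc1OCc9ccccc9 | intermediate (not isolated)
33 | 2,6-bis(benzyloxy)-4-[2,3,4-tris(benzyloxy)-6-(methoxymethoxy)phenoxy]phenol (rings E–F phenol) | Oc1c(OCc9ccccc9)cc(Oc2c(OCOC)cc(OCc9ccccc9)c(OCc9ccccc9)c2OCc9ccccc9)cc1OCc9ccccc9 | intermediate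
34 | 4-{2,6-bis(benzyloxy)-4-[2,3,4-tris(benzyloxy)-6-(methoxymethoxy)phenoxy]phenoxy}-2,6-difluorobenzaldehyde | O=Cc1c(F)cc(Oc3c(OCc9ccccc9)cc(Oc2c(OCOC)cc(OCc9ccccc9)c(OCc9ccccc9)c2OCc9ccccc9)cc3OCc9ccccc9)cc1F | intermediate
35 | 2,6-bis(benzyloxy)-4-{2,6-bis(benzyloxy)-4-[2,3,4-tris(benzyloxy)-6-(methoxymethoxy)phenoxy]phenoxy}benzaldehyde | O=Cc1c(OCc9ccccc9)cc(Oc3c(OCc9ccccc9)cc(Oc2c(OCOC)cc(OCc9ccccc9)c(OCc9ccccc9)c2OCc9ccccc9)cc3OCc9ccccc9)cc1OCc9ccccc9 | intermediate
36 | 2,6-bis(benzyloxy)-4-{2,6-bis(benzyloxy)-4-[2,3,4-tris(benzyloxy)-6-(methoxymethoxy)phenoxy]phenoxy}phenyl formate | O=COc1c(OCc9ccccc9)cc(Oc3c(OCc9ccccc9)cc(Oc2c(OCOC)cc(OCc9ccccc9)c(OCc9ccccc9)c2OCc9ccccc9)cc3OCc9ccccc9)cc1OCc9ccccc9 | intermediate (not isolated)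
37 | 2,6-bis(benzyloxy)-4-{2,6-bis(benzyloxy)-4-[2,3,4-tris(benzyloxy)-6-(methoxymethoxy)phenoxy]phenoxy}phenol | Oc1c(OCc9ccccc9)cc(Oc3c(OCc9ccccc9)cc(Oc2c(OCOC)cc(OCc9ccccc9)c(OCc9ccccc9)c2OCc9ccccc9)cc3OCc9ccccc9)cc1OCc9ccccc9 | intermediate
38 | 1,2,3-tris(benzyloxy)-5-{2,6-bis(benzyloxy)-4-[2,3,4-tris(benzyloxy)-6-(methoxymethoxy)phenoxy]phenoxy}benzene | COCOc1cc(OCc9ccccc9)c(OCc9ccccc9)c(OCc9ccccc9)c1Oc2cc(OCc9ccccc9)c(Oc3cc(OCc9ccccc9)c(OCc9ccccc9)c(OCc9ccccc9)c3)c(OCc9ccccc9)c2 | intermediate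
39 | 3,4,5-tris(benzyloxy)-2-{3,5-bis(benzyloxy)-4-[3,4,5-tris(benzyloxy)phenoxy]phenoxy}phenol (rings E–G phenol) | Oc1cc(OCc9ccccc9)c(OCc9ccccc9)c(OCc9ccccc9)c1Oc2cc(OCc9ccccc9)c(Oc3cc(OCc9ccccc9)c(OCc9ccccc9)c(OCc9ccccc9)c3)c(OCc9ccccc9)c2 | intermediate
40 | 2,6-difluoro-4-(aryloxy of 21)benzaldehyde | O=Cc1c(F)cc(Oc3c(OCc9ccccc9)c(OCc9ccccc9)c(OCc9ccccc9)cc3Oc2c(OCc9ccccc9)cc(Oc4c(OCc9ccccc9)cc(OCc9ccccc9)cc4OCc9ccccc9)cc2OCc9ccccc9)cc1F | intermediate (not isolated)
41 | 2-fluoro-4-(aryloxy of 21)-6-(aryloxy of 39)benzaldehyde, hexadecabenzyl ether | O=Cc1c(F)cc(Oc3c(OCc9ccccc9)c(OCc9ccccc9)c(OCc9ccccc9)cc3Oc2c(OCc9ccccc9)cc(Oc4c(OCc9ccccc9)cc(OCc9ccccc9)cc4OCc9ccccc9)cc2OCc9ccccc9)cc1Oc5cc(OCc9ccccc9)c(OCc9ccccc9)c(OCc9ccccc9)c5Oc6cc(OCc9ccccc9)c(Oc7cc(OCc9ccccc9)c(OCc9ccccc9)c(OCc9ccccc9)c7)c(OCc9ccccc9)c6 | intermediate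
42 | 2-(benzyloxy)-4-(aryloxy of 21)-6-(aryloxy of 39)benzaldehyde, heptadecabenzyl ether | O=Cc1c(OCc9ccccc9)cc(Oc3c(OCc9ccccc9)c(OCc9ccccc9)c(OCc9ccccc9)cc3Oc2c(OCc9ccccc9)cc(Oc4c(OCc9ccccc9)cc(OCc9ccccc9)cc4OCc9ccccc9)cc2OCc9ccccc9)cc1Oc5cc(OCc9ccccc9)c(OCc9ccccc9)c(OCc9ccccc9)c5Oc6cc(OCc9ccccc9)c(Oc7cc(OCc9ccccc9)c(OCc9ccccc9)c(OCc9ccccc9)c7)c(OCc9ccccc9)c6 | intermediate
43 | 2-(benzyloxy)-4-(aryloxy of 21)-6-(aryloxy of 39)phenyl formate | O=COc1c(OCc9ccccc9)cc(Oc3c(OCc9ccccc9)c(OCc9ccccc9)c(OCc9ccccc9)cc3Oc2c(OCc9ccccc9)cc(Oc4c(OCc9ccccc9)cc(OCc9ccccc9)cc4OCc9ccccc9)cc2OCc9ccccc9)cc1Oc5cc(OCc9ccccc9)c(OCc9ccccc9)c(OCc9ccccc9)c5Oc6cc(OCc9ccccc9)c(Oc7cc(OCc9ccccc9)c(OCc9ccccc9)c(OCc9ccccc9)c7)c(OCc9ccccc9)c6 | intermediate (not isolated)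
44 | 2-(benzyloxy)-4-(aryloxy of 21)-6-(aryloxy of 39)phenol, heptadecabenzyl ether of the target | Oc1c(OCc9ccccc9)cc(Oc3c(OCc9ccccc9)c(OCc9ccccc9)c(OCc9ccccc9)cc3Oc2c(OCc9ccccc9)cc(Oc4c(OCc9ccccc9)cc(OCc9ccccc9)cc4OCc9ccccc9)cc2OCc9ccccc9)cc1Oc5cc(OCc9ccccc9)c(OCc9ccccc9)c(OCc9ccccc9)c5Oc6cc(OCc9ccccc9)c(Oc7cc(OCc9ccccc9)c(OCc9ccccc9)c(OCc9ccccc9)c7)c(OCc9ccccc9)c6 | intermediate
45 | CNP0130704.0 | Oc1cc(O)c(Oc2cc(O)c(Oc3cc(O)c(O)c(O)c3Oc3cc(O)c(O)c(Oc4cc(O)c(O)c(O)c4Oc4cc(O)c(Oc5cc(O)c(O)c(O)c5)c(O)c4)c3)c(O)c2)c(O)c1 | target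

**Totals and risks**

Total step count: 29. Longest linear sequence: 17 steps (steps 13 to 25, then 26 to 29).

The three steps most likely to fail:

1. Step 26. The first substitution may lose site control, with the phenoxide of 21 adding at an ortho fluoride as well as at the para one; in the one-pot mode this leads on to regioisomeric and doubly substituted mixtures. The fallback sets out from 39 and 21 and returns at 42, so that steps 26 and 27 are both replaced and every C–O bond of ring D is made at a carbon with a single leaving group. Purchased 4-bromo-2,6-difluorobenzaldehyde (O=Cc1c(F)cc(Br)cc1F) would be treated with one equivalent of BnOH and NaH in DMF to give 2-(benzyloxy)-4-bromo-6-fluorobenzaldehyde F1; the two fluorides are equivalent and bromide is inert to SNAr. The one remaining fluoride would then be displaced by the phenoxide of 39 (Cs2CO3, DMF, 50 °C) to give 2-(benzyloxy)-4-bromo-6-(aryloxy of 39)benzaldehyde F2. The para C–O bond would finally be formed by Ullmann coupling of this aryl bromide with 21 (copper monoiodide CuI, picolinic acid, K3PO4, DMSO, 90 °C), which should give 42.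

2. Step 8. Attack at the open ortho fluoride C6 of 15 may compete with attack at the para carbon, which is flanked by the MOM ether, so that the ring B oxygen ends up on the wrong carbon of ring C. The fallback sets out from 26 and 10 and returns at 21, replacing steps 6 to 12 with a ring C electrophile that has one leaving group only. Salicylaldehyde 26 would be converted with Tf2O and pyridine in CH2Cl2 at 0 °C into 3,4,5-tris(benzyloxy)-2-formylphenyl trifluoromethanesulfonate F3. Palladium-catalysed C–O coupling of F3 with phenol 10 (Pd(OAc)2, t-BuXPhos, K3PO4, toluene, 100 °C) should give 2,3,4-tris(benzyloxy)-6-{2,6-bis(benzyloxy)-4-[2,4,6-tris(benzyloxy)phenoxy]phenoxy}benzaldehyde F4. Baeyer–Villiger oxidation with mCPBA would give 2,3,4-tris(benzyloxy)-6-{2,6-bis(benzyloxy)-4-[2,4,6-tris(benzyloxy)phenoxy]phenoxy}phenyl formate F5, and methanolysis (K2CO3, MeOH) would then give 21.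

3. Step 29. Hydrogenolysis may stall after partial debenzylation, because the substrate changes from lipophilic to very polar and the catalyst surface becomes fouled, and the polyphenol may oxidise in air over a long reaction time. The fallback sets out from 44 and returns at 45: Lewis-acid debenzylation with BCl3 and pentamethylbenzene as benzyl cation scavenger in CH2Cl2 at −78 °C, then MeOH quench. The diaryl ethers are inert to these conditions, and no new compound arises (F0).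

Further compounds
F1 | step 26 | 2-(benzyloxy)-4-bromo-6-fluorobenzaldehyde | O=Cc1c(F)cc(Br)cc1OCc9ccccc9
F2 | step 26 | 2-(benzyloxy)-4-bromo-6-(aryloxy of 39)benzaldehyde | O=Cc1c(OCc9ccccc9)cc(Br)cc1Oc5cc(OCc9ccccc9)c(OCc9ccccc9)c(OCc9ccccc9)c5Oc6cc(OCc9ccccc9)c(Oc7cc(OCc9ccccc9)c(OCc9ccccc9)c(OCc9ccccc9)c7)c(OCc9ccccc9)c6
F3 | step 8 | 3,4,5-tris(benzyloxy)-2-formylphenyl trifluoromethanesulfonate | O=Cc1c(OS(=O)(=O)C(F)(F)F)cc(OCc9ccccc9)c(OCc9ccccc9)c1OCc9ccccc9
F4 | step 8 | 2,3,4-tris(benzyloxy)-6-{2,6-bis(benzyloxy)-4-[2,4,6-tris(benzyloxy)phenoxy]phenoxy}benzaldehyde | O=Cc1c(Oc2c(OCc9ccccc9)cc(Oc3c(OCc9ccccc9)cc(OCc9ccccc9)cc3OCc9ccccc9)cc2OCc9ccccc9)cc(OCc9ccccc9)c(OCc9ccccc9)c1OCc9ccccc9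
F5 | step 8 | 2,3,4-tris(benzyloxy)-6-{2,6-bis(benzyloxy)-4-[2,4,6-tris(benzyloxy)phenoxy]phenoxy}phenyl formate | O=COc1c(Oc2c(OCc9ccccc9)cc(Oc3c(OCc9ccccc9)cc(OCc9ccccc9)cc3OCc9ccccc9)cc2OCc9ccccc9)cc(OCc9ccccc9)c(OCc9ccccc9)c1OCc9ccccc9
F0 | step 29 | none | none
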